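Assumption: (1R,5R)-(+)-β-pinene (1), the less common enantiomer, is taken as a purchasable enantiopure material. The target SMILES requires this series: its bridgeheads read C1 S and C5 R once C2 carries oxygen.

Locants: pinane atoms are unprimed (C1–C7, with C6 the CMe2 bridge). Chromene atoms are primed (O1', C3', C4', C4a', C5'–C8', C8a'). The spiro atom is C2 (= C2').

## Structural features

- The target is a 3',4'-dihydro-2'H-chromene-5',7'-dione. Its carbocycle is the enol ether of tetramethylated syncarpic acid (C5'=O, C6'Me2, C7'=O, C8'Me2, C4a'=C8a'–O1'). Its dihydropyran ring (O1', C2, C3', C4', C4a', C8a') is spiro-joined at C2 to a pinane (6,6-dimethylbicyclo[3.1.1]heptane).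
- There are four stereocentres: the bridgeheads C1 (S) and C5 (R), the fully substituted spiro carbon C2 (S) next to C1, and C4' (R), which is 1,3 to C2 across C3'H2.
- In space, O1' is anti and C3' is syn to the C6 gem-dimethyl bridge. The isopropyl group at C4' lies on the face of the pyran ring that carries C1, trans to the C3 methylene.
- The tertiary C2–O1' bond is cyclobutylcarbinyl and its leaving group would be a vinylogous carboxylate. A cation at C2 invites Wagner–Meerwein shift or opening to a p-menthene, and a radical at C2 opens the cyclobutane. The non-enolisable C5'–C6'–C7' 1,3-diketone is open to retro-Claisen cleavage by hard nucleophiles.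
- The real difficulty is to make the hindered C2–O1' bond on the correct face without charge or spin at C2, and to fix C4' relative to C2. A cycloaddition does both at once but leaves C4' to an endo/exo preference.
- The key step exploits this feature: with a C3'=C4' double bond, the ring O1'–C2–C3'=C4'–C4a'=C8a' is a 2H-pyran, the valence isomer of a 1-oxatriene whose terminus is C2. C2 is then the exocyclic alkene carbon of the pinane, and its two faces are sharply differentiated by the C6 bridge.

## Logic of the disconnections

In one sentence: the spiro-pyran ring and its C2–O1' stereocentre come from an oxa-6π electrocyclisation of a 1-oxatriene that a propargyl Claisen rearrangement releases from 12.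

**16 ⇒ 15.** The C3'–H and C4'–H bonds are cut, which restores the C3'=C4' double bond. This turns the dihydropyran into a 2H-pyran and removes C4' as a stereocentre, so that it is set last, by relay from C2. The forward step must deliver hydrogen to the face of C3'=C4' that carries the C3 methylene, away from C1 and the C6 bridge.

**15 ⇒ 12 (key).** The C2–O1' bond is cut by retro-6π to 1-oxatriene 14. Prototropy leads back to allene 13, and the C4'–C4a' bond is cut by retro-[3,3], with oxygen reconnected to C2 as a propargylic enol ether. The pyran ring, the spiro stereocentre and one C–C bond disappear together, and 12 is a plain ether of two halves of similar size. Both bonds form in pericyclic steps, so C2 is never a cation or a radical. The forward step requires three things: the [3,3] shift must outrun heterolysis of the tertiary ether, closure must give the pyran and not a furan, and oxygen must bond to the C2 face anti to C6.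

**12 ⇒ 6 + 10.** The enol ether O–C8a' bond is cut. This is the convergent union (C14 + C10) by addition–elimination of alkoxide 11 at the β-carbon of a β-chloroenone. The demand is that a hindered alkoxide attacks the β-carbon and not a ring carbonyl.

**6 ⇒ 3 + 4.** The C2–C3' bond is cut: acetylide addition to a ketone. 4 supplies C3', C4' and the isopropyl group in one piece. The carbinol configuration need not be controlled, because step 7 erases it.

**3 ⇒ 1.** The C2=O bond is traced to the exocyclic C=CH2. Both bridgehead stereocentres are bought with 1.

**10 ⇒ 9 ⇒ 8 ⇒ 7.** The C–Cl bond comes from the enol C–OH. The acetyl group is put back as a blocking group, and the four C–CH3 bonds are cut. The syncarpic core thus comes from an aromatic acylphloroglucinol by exhaustive C-methylation, which is well precedented.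

## Other disconnections considered

**Alternative 1:** This is the obvious route. C3'–C4' and C2–O1' are cut together by retro-hetero-Diels–Alder. Forward: Knoevenagel condensation of 9 with isobutyraldehyde gives the heterodiene A1 (isobutylidene syncarpic acid), and inverse-demand [4+2] with 1 gives 16. It is the shortest plan. However, C4' is set only by the endo/exo orientation of the isopropyl terminus of A1 towards 1, and the two approach modes are expected to differ little in energy, so both C4' epimers should form. The asynchronous transition state also places positive charge on C2, so acid or heat can divert material into rearranged terpenes. The chosen plan sets C2 and C4' in two separately controlled events.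

**Alternative 2:** Only C2–O1' is cut. Forward key step: 6-endo Markovnikov cycloetherification of the enol OH of A2 onto its exocyclic C3'=C2 alkene. A2 is a 2-alkylsyncarpic acid with C4' already set, reachable from A1 by enantioselective conjugate alkenylation. Every practical mode of this closure (Brønsted acid, halonium ion, metal-hydride hydrogen-atom transfer) develops cationic or radical character at C2, the cyclobutylcarbinyl position. Skeletal rearrangement or ring opening is therefore the expected competitor. An extra catalyst-controlled step is also needed for C4'. The chosen plan makes the same bond by electrocyclisation.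

**Alternative 3:** The four C–CH3 bonds at C6' and C8' are cut. Forward key step: dearomative tetra-C-methylation of the phloroglucinol-derived chromane-5,7-diol A3. Without an acyl group on the ring, O-methylation and methylation at C4a' are expected to compete with the desired pattern. A3 itself would still have to be assembled by a cycloaddition with 1, so the stereochemical problem is moved, not solved, and the route is longer.

Key step: step 7

## Route

Step 1
Reactants: 1 (1R,5R)-(+)-β-pinene
Product: 3 (1S,5R)-(−)-nopinone [(1S,5R)-6,6-dimethylbicyclo[3.1.1]heptan-2-one], via secondary ozonide 2 (not isolated)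
Conditions: O3, CH2Cl2, −78 °C; then Me2S, −78 °C → rt
Reagents that add atoms: ozone, [O-][O+]=O
Why: Ozonolysis of the 1,1-disubstituted exocyclic alkene with reductive cleavage of the ozonide; the =CH2 carbon leaves as formaldehyde. No stereocentre is made, and C1 and C5 are bridgeheads that cannot epimerise.

Step 2
Reactants: 3 (−)-nopinone; 4 3-methylbut-1-yne
Product: 6 (1S,2S,5R)-6,6-dimethyl-2-(3-methylbut-1-yn-1-yl)bicyclo[3.1.1]heptan-2-ol, via lithium 3-methylbut-1-yn-1-ide 5 (not isolated)
Conditions: 4, n-BuLi, THF, −78 °C; then 3, −78 → 0 °C; then H2O
Reagents that add atoms: none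
Why: 1,2-Addition of a lithium acetylide to a ketone at low temperature, which limits enolisation of 3. The acetylide should enter anti to the C6 bridge, but the configuration of this carbinol is of no consequence because C2 becomes trigonal again in step 7.

Step 3
Reactants: 7 2,4,6-trihydroxyacetophenone
Product: 8 2-acetyl-3-hydroxy-4,4,6,6-tetramethylcyclohex-2-ene-1,5-dione (acetylsyncarpic acid)
Conditions: NaOMe, MeI, MeOH, 0 °C → reflux; acidic work-up
Reagents that add atoms: iodomethane, CI
Why: Exhaustive dearomative C-methylation of an acylphloroglucinol. Each of the two free ring carbons is methylated twice, and the acyl-stabilised trione enolate that remains should be too weakly nucleophilic to react further.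

Step 4
Reactants: 8 acetylsyncarpic acid
Product: 9 syncarpic acid (5-hydroxy-2,2,6,6-tetramethylcyclohex-4-ene-1,3-dione, the enol of 2,2,4,4-tetramethylcyclohexane-1,3,5-trione)
Conditions: 6 M aq. HCl, reflux
Reagents that add atoms: none
Why: Acid-mediated retro-Claisen deacylation of a 2-acyl-1,3-dione; the quaternary gem-dimethyl positions are inert.

Step 5
Reactants: 9 syncarpic acid
Product: 10 5-chloro-2,2,6,6-tetramethylcyclohex-4-ene-1,3-dione
Conditions: (COCl)2, DMF (cat.), CH2Cl2, 0 °C → rt
Reagents that add atoms: oxalyl chloride, ClC(=O)C(=O)Cl
Why: Conversion of a vinylogous acid into its vinylogous acid chloride (β-chloroenone) under Vilsmeier catalysis. The carbonyl positions of 9 are equivalent by symmetry, so a single chloride should result.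

Step 6
Reactants: 6 propargylic alcohol; 10 β-chloroenone
Product: 12 5-{[(1S,2S,5R)-6,6-dimethyl-2-(3-methylbut-1-yn-1-yl)bicyclo[3.1.1]heptan-2-yl]oxy}-2,2,6,6-tetramethylcyclohex-4-ene-1,3-dione, via potassium alkoxide 11 (not isolated)
Conditions: 6, KH, THF, 0 °C; then 10, 0 °C → rt; neutral work-up, used without silica chromatography
Reagents that add atoms: none
Why: Addition–elimination (SNV) of an alkoxide at the β-carbon of a β-chloroenone. 10 has no enolisable hydrogen and 6 no acidic C–H, so KH should only form the alkoxide; the C2–O bond of 6 is untouched.

Step 7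
Reactants: 12 propargyl enol ether
Product: 15 (1S,2S,5R)-4'-isopropyl-6,6,6',6',8',8'-hexamethylspiro[bicyclo[3.1.1]heptane-2,2'-chromene]-5',7'(6'H,8'H)-dione, via allenyl trione 13 (not isolated), via 1-oxatriene 14 (not isolated)
Conditions: imidazole (10 mol %), PhMe, 100 °C
Reagents that add atoms: none
Why: Propargyl Claisen rearrangement, prototropy and oxa-6π electrocyclisation in sequence, the cascade known for propargyl vinyl ethers with an acceptor on the vinyl carbon (closest types: propargyl vinyl ether → 2H-pyran, aryl propargyl ether → 2H-chromene). The [3,3] shift through the six-centre array C4a'=C8a'–O–C2···C3'≡C4' makes C4'–C4a' and breaks the strained tertiary O–C2 bond in concert, so C2 never carries a charge or a spin; the product is allenyl trione 13. 13 is a strong enol acid, and imidazole shuttles its proton from oxygen to the central allene carbon C3' (formally a 1,5-H shift) to give 1-oxatriene 14, in which the exocyclic C3'=C2 alkene of the pinane is the triene terminus. 14 closes by thermal disrotatory 6π electrocyclisation between a carbonyl oxygen and C2; this closes the pyran, the only ring formed, and the two ring carbonyls flanking C4a' are equivalent, so there is no regiochemical issue. The new stereocentre C2 is controlled by the pinane: oxygen should bond to the face of C2 anti to the C6 gem-dimethyl bridge, the face that reagents take on the exocyclic alkene of β-pinene, which puts O1' anti and C3' syn to that bridge as in 16. The carbinol configuration of 12 and the axial chirality of 13 are erased in 14, so nothing upstream needs control. The step needs rearrangement ahead of ionisation of the tertiary ether (apolar solvent, imidazole buffer), pyran ahead of furan closure (no π-acidic metal, proton delivered to C3'), and kinetic control at C2 (the lowest temperature that drives the [3,3] step, since retro-6π would equilibrate C2).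

Step 8
Reactants: 15 spiro-2H-pyran
Product: 16 (1S,2S,4'R,5R)-4'-isopropyl-6,6,6',6',8',8'-hexamethyl-3',4'-dihydrospiro[bicyclo[3.1.1]heptane-2,2'-chromene]-5',7'(6'H,8'H)-dione (target)
Conditions: H2 (1 atm), 10% Pd/C, EtOAc, rt
Reagents that add atoms: none
Why: Heterogeneous syn-hydrogenation of the C3'=C4' bond of a fused 2H-pyran, the standard reduction of 2H-chromenes to chromanes; the tetrasubstituted, acceptor-bearing C4a'=C8a' enol ether and the ketones should not be reduced. H2 should add to the pyran face that carries the C3 methylene, because the other face is covered by C1 and the C6 bridge (its endo methyl lies over C3'); this places H on the C3 face and the isopropyl group on the C1 face, i.e. 4'R.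

## Compound list

1 | (1R,5R)-(+)-β-pinene, (1R,5R)-6,6-dimethyl-2-methylidenebicyclo[3.1.1]heptane | C=C1CC[C@@H]2C[C@H]1C2(C)C | starting material
2 | secondary ozonide of 1, (1S,5R)-6,6-dimethylspiro[bicyclo[3.1.1]heptane-2,3'-[1,2,4]trioxolane], C2 configuration unspecified | C1OC2(CC[C@@H]3C[C@H]2C3(C)C)OO1 | intermediate (not isolated)
3 | (1S,5R)-(−)-nopinone, (1S,5R)-6,6-dimethylbicyclo[3.1.1]heptan-2-one | O=C1CC[C@@H]2C[C@H]1C2(C)C | intermediate
4 | 3-methylbut-1-yne | CC(C)C#C | starting material
5 | lithium 3-methylbut-1-yn-1-ide | [Li+].[C-]#CC(C)C | intermediate (not isolated)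
6 | (1S,2S,5R)-6,6-dimethyl-2-(3-methylbut-1-yn-1-yl)bicyclo[3.1.1]heptan-2-ol (alkynyl anti, OH syn to the C6 bridge) | CC(C)C#C[C@]1(O)CC[C@@H]2C[C@H]1C2(C)C | intermediate
7 | 2,4,6-trihydroxyacetophenone | CC(=O)c1c(O)cc(O)cc1O | starting material
8 | 2-acetyl-3-hydroxy-4,4,6,6-tetramethylcyclohex-2-ene-1,5-dione (acetylsyncarpic acid) | CC(=O)C1=C(O)C(C)(C)C(=O)C(C)(C)C1=O | intermediate
9 | syncarpic acid, 5-hydroxy-2,2,6,6-tetramethylcyclohex-4-ene-1,3-dione | O=C1C=C(O)C(C)(C)C(=O)C1(C)C | intermediate
10 | 5-chloro-2,2,6,6-tetramethylcyclohex-4-ene-1,3-dione | O=C1C=C(Cl)C(C)(C)C(=O)C1(C)C | intermediate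
11 | potassium (1S,2S,5R)-6,6-dimethyl-2-(3-methylbut-1-yn-1-yl)bicyclo[3.1.1]heptan-2-olate | CC(C)C#C[C@]1([O-])CC[C@@H]2C[C@H]1C2(C)C.[K+] | intermediate (not isolated)
12 | 5-{[(1S,2S,5R)-6,6-dimethyl-2-(3-methylbut-1-yn-1-yl)bicyclo[3.1.1]heptan-2-yl]oxy}-2,2,6,6-tetramethylcyclohex-4-ene-1,3-dione | CC(C)C#C[C@]1(OC2=CC(=O)C(C)(C)C(=O)C2(C)C)CC[C@@H]2C[C@H]1C2(C)C | intermediate
13 | 3-hydroxy-4,4,6,6-tetramethyl-2-{3-methyl-1-[(1S,5R)-6,6-dimethylbicyclo[3.1.1]heptan-2-ylidene]but-1-en-2-yl}cyclohex-2-ene-1,5-dione (allene axis unspecified) | CC(C)C(=C=C1CC[C@@H]2C[C@H]1C2(C)C)C1=C(O)C(C)(C)C(=O)C(C)(C)C1=O | intermediate (not isolated)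
14 | 2,2,4,4-tetramethyl-6-{3-methyl-1-[(1S,5R)-6,6-dimethylbicyclo[3.1.1]heptan-2-ylidene]butan-2-ylidene}cyclohexane-1,3,5-trione (geometry of the pinane C=C unspecified) | CC(C)C(C=C1CC[C@@H]2C[C@H]1C2(C)C)=C1C(=O)C(C)(C)C(=O)C(C)(C)C1=O | intermediate (not isolated)
15 | (1S,2S,5R)-4'-isopropyl-6,6,6',6',8',8'-hexamethylspiro[bicyclo[3.1.1]heptane-2,2'-chromene]-5',7'(6'H,8'H)-dione (O1' anti to the C6 bridge) | CC(C)C1=C[C@]2(CC[C@@H]3C[C@H]2C3(C)C)OC2=C1C(=O)C(C)(C)C(=O)C2(C)C | intermediate
16 | (1S,2S,4'R,5R)-4'-isopropyl-6,6,6',6',8',8'-hexamethyl-3',4'-dihydrospiro[bicyclo[3.1.1]heptane-2,2'-chromene]-5',7'(6'H,8'H)-dione | CC(C)[C@H]1C[C@]2(CC[C@@H]3C[C@H]2C3(C)C)OC2=C1C(=O)C(C)(C)C(=O)C2(C)C | target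

## Step count and least certain steps

Total: 8 steps. Longest linear sequence: 6 steps (7 → 8 → 9 → 10 → 12 → 15 → 16; steps 3–8). The terpene branch (steps 1–2) joins at step 6.

**Step 7 (key step).** Three processes could defeat it.
- Heterolysis of the strained tertiary propargylic C2–O bond could occur before the [3,3] shift; the leaving group is a syncarpate, so this gives elimination and pinane rearrangement.
- 5-exo closure of the enol onto the central allene carbon would give a furan.
- Facial selectivity at C2 could erode through reversible ring opening of the 2H-pyran at the reaction temperature, since the epimer with oxygen syn to the C6 bridge may be of similar stability.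

Fallback, setting out from 9 and 1 and coming back at 16: Knoevenagel condensation of 9 with isobutyraldehyde (ethylenediammonium diacetate cat., excess 1, CH2Cl2, rt → 40 °C) should give 2,2,4,4-tetramethyl-6-(2-methylpropylidene)cyclohexane-1,3,5-trione F1. F1 would be trapped as it forms by 1 in an inverse-demand hetero-Diels–Alder reaction, and 16 would be separated from its C4' epimer by chromatography.

**Step 6.** The hindered tertiary alkoxide may attack a ring carbonyl of 10 (retro-Claisen ring cleavage) or fail to add at the β-carbon, which is flanked by a quaternary centre. Loss of acetylide from the alkoxide on warming is a further drain.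

Fallback, setting out from 8 and 3 and coming back at 15:
- Kabbe condensation (pyrrolidine, PhMe, reflux, water removal) should join the acetyl methyl of 8 to the carbonyl of 3 and close the ring by oxa-Michael addition on the C2 face anti to the C6 bridge. The product would be (1S,2S,5R)-6,6,6',6',8',8'-hexamethylspiro[bicyclo[3.1.1]heptane-2,2'-chromene]-4',5',7'(3'H,6'H,8'H)-trione F2.
- Deprotonation at C3', the only enolisable position, and triflation (KHMDS, PhNTf2, THF, −78 °C) should give the 4'-dienyl triflate F3.
- Negishi coupling with i-PrZnBr (Pd(OAc)2, CPhos, THF, rt) would install the isopropyl group and give 15.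

**Step 8.** Face discrimination on the metal surface may be insufficient, because the bias comes from the C2 substituents two atoms away. The alkene is also hindered (quaternary C2 on one side, isopropyl on the other) and may reduce slowly, and the allylic C2–O1' bond may undergo hydrogenolysis.

Fallback, setting out from 15 and coming back at 16: the surface reaction is replaced by a stepwise radical reduction by metal-hydride hydrogen-atom transfer (Mn(dpm)3, PhSiH3, TBHP, i-PrOH, rt). H• adds to C3' to give a C4' radical conjugated with the enol ether, and the second hydrogen is then taken up on the less hindered face under product-stability control. The radical is three bonds away from the cyclobutane, so the pinane should survive, and no C–O hydrogenolysis pathway exists. No new isolated compound is formed.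

## Further compounds

F1 | step 7 | 2,2,4,4-tetramethyl-6-(2-methylpropylidene)cyclohexane-1,3,5-trione (isobutylidene syncarpic acid) | CC(C)C=C1C(=O)C(C)(C)C(=O)C(C)(C)C1=O
F2 | step 6 | (1S,2S,5R)-6,6,6',6',8',8'-hexamethylspiro[bicyclo[3.1.1]heptane-2,2'-chromene]-4',5',7'(3'H,6'H,8'H)-trione (C2 arranged as in 16) | O=C1C[C@]2(CC[C@@H]3C[C@H]2C3(C)C)OC2=C1C(=O)C(C)(C)C(=O)C2(C)C
F3 | step 6 | (1S,2R,5R)-6,6,6',6',8',8'-hexamethyl-5',7'-dioxo-5',6',7',8'-tetrahydrospiro[bicyclo[3.1.1]heptane-2,2'-chromen]-4'-yl trifluoromethanesulfonate (C2 arranged in space as in 16; descriptor changes by priority only) | FC(F)(F)S(=O)(=O)OC1=C[C@]2(CC[C@@H]3C[C@H]2C3(C)C)OC2=C1C(=O)C(C)(C)C(=O)C2(C)C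
F0 | step 8 | none | none
A1 | alternative 1 | 2,2,4,4-tetramethyl-6-(2-methylpropylidene)cyclohexane-1,3,5-trione (isobutylidene syncarpic acid) | CC(C)C=C1C(=O)C(C)(C)C(=O)C(C)(C)C1=O
A2 | alternative 2 | 3-hydroxy-4,4,6,6-tetramethyl-2-{(2S)-3-methyl-1-[(1S,5R)-6,6-dimethylbicyclo[3.1.1]heptan-2-ylidene]butan-2-yl}cyclohex-2-ene-1,5-dione (alkene geometry unspecified) | CC(C)[C@@H](C=C1CC[C@@H]2C[C@H]1C2(C)C)C1=C(O)C(C)(C)C(=O)C(C)(C)C1=O
A3 | alternative 3 | (1S,2S,4'R,5R)-4'-isopropyl-6,6-dimethyl-3',4'-dihydrospiro[bicyclo[3.1.1]heptane-2,2'-chromene]-5',7'-diol | CC(C)[C@H]1C[C@]2(CC[C@@H]3C[C@H]2C3(C)C)Oc2cc(O)cc(O)c21
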